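The readings are calculated for an exercise, noise included.

I decide to count one thing in this flask with 2.50 equiv of reagent: how many turnovers the drain into side product has made by 2.5 d.

the same everywhere: left-handed substrate 0.050 M; right-handed substrate 0.050 M

|  | reagent | remark | time |
|---|---|---|---|
| summer | 3.5 equiv | run made earlier |  |
| noon | 5.5 equiv | run made earlier |  |
| flask | 2.50 equiv |  | 2.5 d |

| run | time / d | right-handed substrate / % | left-handed substrate / % | side product / % | left-handed product / % | achiral form / % | right-handed product / % |
|---|---|---|---|---|---|---|---|
| summer | 0.167 | 29.2 | 24.8 | 5.7 | 12.4 | 21.2 | 5.3 |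
| summer | 0.500 | 19.9 | 18.3 | 17.0 | 18.3 | 16.0 | 9.5 |
| summer | 0.833 | 15.8 | 15.8 | 26.7 | 20.6 | 13.0 | 10.4 |
| summer | 1.25 | 12.4 | 12.3 | 35.1 | 22.6 | 8.7 | 11.7 |
| summer | 1.67 | 9.3 | 8.5 | 40.7 | 22.1 | 7.5 | 13.5 |
| summer | 2.50 | 5.6 | 5.5 | 49.1 | 21.2 | 4.9 | 13.8 |
| summer | 3.00 | 3.3 | 3.8 | 53.2 | 20.8 | 3.0 | 14.4 |
| noon | 0.250 | 22.9 | 21.2 | 9.2 | 18.8 | 18.4 | 8.8 |
| noon | 0.333 | 21.1 | 19.3 | 12.1 | 20.4 | 17.4 | 9.8 |
| noon | 0.500 | 18.7 | 16.5 | 16.9 | 22.2 | 14.3 | 11.5 |
| noon | 0.833 | 14.3 | 13.6 | 24.8 | 23.4 | 11.5 | 12.2 |
| noon | 1.25 | 10.5 | 10.4 | 31.9 | 24.1 | 9.7 | 13.8 |
| noon | 2.08 | 6.2 | 4.7 | 42.3 | 24.4 | 5.6 | 14.9 |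
| noon | 3.00 | 3.4 | 2.5 | 49.0 | 23.7 | 3.4 | 16.8 |

(standard deviation of a reading: 0.5 percentage points)

- reagent is single-handed; left-handed substrate and right-handed substrate are mirror images of each other, charged as a racemate, each of them at the stated concentration
- the numbers in the tables scatter by 0.5 percentage points (one standard deviation)
- the handed part of reagent does not stay in what it makes, so the products of the two hands are mirror images too

1. the species in which most of what was charged as left-handed substrate and right-handed substrate together, at 2.5 d sits (right-handed product / right-handed substrate / achiral form / side product / left-handed substrate / left-handed product)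
2. the largest share itself, whichever of these holds it, in percent of the left-handed substrate and right-handed substrate together charged

I call the two substrates and the achiral form together the pool. The drain count n is the natural logarithm of pool plus side product over pool, a first-order count that leaves aside what has gone to product. The summer run at 2.50 d gives n = 1.40. At 3.00 d the summer run reads 1.84 and the noon run 1.84, so I carry n to this flask unchanged.

With the drain alone, I reckon side product at 75.4 %. Now I add the reagent, which takes material into product. Read at 3.00 d, the product sums of the summer and noon runs differ as a power of reagent of 0.310. Scaling the summer sum at 2.50 d down gives me 31.5 % for this flask, and I let the drain act on the remainder. That brings my estimate of side product to 51.6 %. One more process shows late in both runs: left-handed product falls slowly while right-handed product rises. This swing moves material inside the product sum, so I leave my estimate as it is.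

The forecast names side product at 51 %, between 48.5 % and 53.5 %, saying “Side product is the balance”. My figure lies 0.60 percentage points above its value, inside that range.

The flask gives side product at 52.6 %, more than its two products together, which hold 31.0 %.

    reagent + left-handed substrate → left-handed product (k = 0.968 /M/h)
    reagent + right-handed substrate → right-handed product (k = 0.396 /M/h)
    left-handed substrate ⇌ achiral form (K = 0.855, k = 0.346 /h)
    right-handed substrate ⇌ achiral form (K = 0.855, k = 0.346 /h)
    achiral form → side product (k = 0.0776 /h)
    2 reagent → self-condensation product (k = 1.14 /M/h)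
    left-handed product ⇌ right-handed product (k = 0.00674 /h)

This flask's own drain count is 1.44. The neighbour flask with 10.0 equiv of reagent, read at the same time, holds 47.9 % as products. The summer n applied to the remainder gives 39.3 % of side product there, and that flask holds 40.2 %.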